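The target is a C2v-symmetric pair of filicinic acid rings (4,4-dimethylcyclohexane-1,3,5-trione enols, ring atoms C1 to C6) joined through C6 and C6' by one CH2. In each ring, C4 (CMe2), the C5 carbonyl and C6 form a ketone with its two α-carbons, while C1, C2 and C3 form a malonyl unit. The route rests on making bonds C3–C4 and C1–C6 of both rings at once: a twofold Effenberger-type annulation of malonyl dichloride onto the regiodefined bis(silyl enol ether) of 2,8-dimethylnonane-3,7-dione, an acyclic C11 chain whose central CH2 becomes the bridge. The two isobutyryl groups are then placed on C2 and C2'.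

Key step: step 4

Remark on the chemistry: the target has no stereocentre and is drawn as one enol tautomer; all tautomers of the cyclic trione rings are taken as one compound. Ring numbering used throughout: C1 = ring C=O next to the acyl-bearing carbon, C2 = acyl-bearing carbon, C3 = C–OH next to C2, C4 = CMe2, C5 = second C–OH, C6 = carbon bearing the bridging CH2.

Step 1
Reactants: 1 glutaryl dichloride (pentanedioyl dichloride)
Product: 2 N1,N5-dimethoxy-N1,N5-dimethylpentanediamide (bis-Weinreb amide of glutaric acid)
Conditions: MeNHOMe·HCl (2.2 equiv), pyridine (4.5 equiv), CH2Cl2, 0 °C to rt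
Reagents that add atoms: N,O-dimethylhydroxylamine hydrochloride, CNOC.Cl
Why: Twofold N-acylation of the amine by the diacid chloride (amide formation), with pyridine taking up the HCl, should give the bis-Weinreb amide cleanly.

Step 2
Reactants: 2 N1,N5-dimethoxy-N1,N5-dimethylpentanediamide; 3 isopropenylmagnesium bromide (prop-1-en-2-ylmagnesium bromide, THF solution, 2.6 equiv)
Product: 4 2,8-dimethylnona-1,8-diene-3,7-dione (bis(isopropenyl ketone))
Conditions: THF, −10 to 0 °C; inverse quench into cold 1 M HCl; product stored cold with a trace of BHT
Reagents that add atoms: none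
Why: Weinreb ketone synthesis, in which the chelated tetrahedral magnesium adduct stops each addition at the ketone stage and the acidic inverse quench keeps the liberated MeNHOMe protonated so that it should not add to the new α-methylene ketones.

Step 3
Reactants: 4 2,8-dimethylnona-1,8-diene-3,7-dione
Product: 5 2,8-dimethyl-3,7-bis(triethylsilyloxy)nona-2,7-diene (bis(tetrasubstituted silyl enol ether); no E/Z element)
Conditions: Et3SiH (2.3 equiv), RhCl(PPh3)3 (1 mol %), benzene, 50 °C
Reagents that add atoms: triethylsilane, CC[SiH](CC)CC
Why: Rhodium-catalysed 1,4-hydrosilylation of an α,β-unsaturated ketone delivers hydrogen to the terminal CH2 and silicon to oxygen, so each isopropenyl ketone should give only the Me2C=C(OSiEt3) enol ether, a regiochemistry that enolisation of the saturated diketone would not secure.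

Step 4
Reactants: 5 2,8-dimethyl-3,7-bis(triethylsilyloxy)nona-2,7-diene; 6 malonyl dichloride (2.3 equiv)
Product: 8 6,6'-methylenebis(3,5-dihydroxy-4,4-dimethylcyclohexa-2,5-dien-1-one) (methylenebis(filicinic acid)), via bis(β-keto acid chloride) 7 (not isolated)
Conditions: 5 added slowly to 6, Et2O, −20 °C to rt; then KOH, BnEt3NCl, H2O, rt; then HCl to pH 2
Reagents that add atoms: none
Why: Each Me2C= terminus of 5 is C-acylated by one COCl group of malonyl dichloride, which makes bond C3–C4, sets the quaternary C4 and releases Et3SiCl to give 7; the freed C5 ketone can then enolise only toward C6, and that enol carbon attacks the pendant COCl (or the acylketene formed from it by loss of HCl) to make bond C1–C6. The closest known reaction type is the Effenberger cyclisation of cyclohexanone enol ethers with malonyl dichloride to bicyclo[3.3.1]nonane-2,4,9-triones, which also creates a quaternary carbon at the substituted enol ether carbon; here it is applied twice to an acyclic bis(enol ether). Each six-membered ring closes in a 6-(enolendo)-exo-trig mode. No stereocentre is formed, since the product is achiral and fully enolised. The step needs C- over O-acylation in the ring closure and must avoid the 4-hydroxy-2-pyranone channel; placing the enol ether double bond at CMe2 puts the intermolecular acylation on the carbon that becomes quaternary, so the 1,3-diketone of 7 cannot enolise between C3 and C5 and the only enol available closes the carbocycle. Slow addition of 5 to excess 6 should suppress bridging of two chains by one malonyl unit, and the KOH and phase-transfer treatment should complete ring closure and extract 8 as its salt.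

Step 5
Reactants: 8 6,6'-methylenebis(3,5-dihydroxy-4,4-dimethylcyclohexa-2,5-dien-1-one); 9 isobutyryl chloride (2-methylpropanoyl chloride, 2.2 equiv)
Product: 11 6,6'-methylenebis[3,5-dihydroxy-4,4-dimethyl-2-(2-methylpropanoyl)cyclohexa-2,5-dien-1-one] (target, CNP0353497.0), via bis(enol isobutyrate) 10 (not isolated)
Conditions: Et3N (5 equiv), CH2Cl2, 0 °C; then DMAP (0.2 equiv), rt; 1 M HCl work-up
Reagents that add atoms: none
Why: O-acylation of the vinylogous acids followed by DMAP-catalysed O-to-C acyl migration (the standard route to 2-acylcyclohexane-1,3-diones) should move each isobutyryl group to C2, the only unsubstituted carbon between two ring carbonyls, where the product is held as a stabilised enolate.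

Compound list
1 | glutaryl dichloride (pentanedioyl dichloride) | O=C(Cl)CCCC(=O)Cl | starting material
2 | N1,N5-dimethoxy-N1,N5-dimethylpentanediamide | CON(C)C(=O)CCCC(=O)N(C)OC | intermediate
3 | isopropenylmagnesium bromide | CC(=C)[Mg]Br | starting material
4 | 2,8-dimethylnona-1,8-diene-3,7-dione | C=C(C)C(=O)CCCC(=O)C(C)=C | intermediate
5 | 2,8-dimethyl-3,7-bis(triethylsilyloxy)nona-2,7-diene | CC(C)=C(CCCC(=C(C)C)O[Si](CC)(CC)CC)O[Si](CC)(CC)CC | intermediate
6 | malonyl dichloride (propanedioyl dichloride) | O=C(Cl)CC(=O)Cl | starting material
7 | 4,4,10,10-tetramethyl-3,5,9,11-tetraoxotridecanedioyl dichloride (bis(β-keto acid chloride), not isolated) | CC(C)(C(=O)CC(=O)Cl)C(=O)CCCC(=O)C(C)(C)C(=O)CC(=O)Cl | intermediate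
8 | 6,6'-methylenebis(3,5-dihydroxy-4,4-dimethylcyclohexa-2,5-dien-1-one) | O=C1C=C(O)C(C)(C)C(O)=C1CC1=C(O)C(C)(C)C(O)=CC1=O | intermediate
9 | isobutyryl chloride (2-methylpropanoyl chloride) | CC(C)C(=O)Cl | starting material
10 | methylenebis(5-hydroxy-6,6-dimethyl-3-oxocyclohexa-1,4-diene-4,1-diyl) bis(2-methylpropanoate) (bis(enol isobutyrate), not isolated) | CC(C)C(=O)OC1=CC(=O)C(CC2=C(O)C(C)(C)C(OC(=O)C(C)C)=CC2=O)=C(O)C1(C)C | intermediate
11 | 6,6'-methylenebis[3,5-dihydroxy-4,4-dimethyl-2-(2-methylpropanoyl)cyclohexa-2,5-dien-1-one] | CC(C)C(=O)C1=C(O)C(C)(C)C(O)=C(CC2=C(O)C(C)(C)C(O)=C(C(=O)C(C)C)C2=O)C1=O | target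

Total step count: 5
Longest linear sequence: 5 steps (1 → 2 → 4 → 5 → 8 → 11)

Steps most likely to fail

Step 4 (key step). The ring closure may go through the enol oxygen instead of carbon, giving enol lactones that are lost by hydrolysis in the KOH stage. One malonyl unit may also bridge two chains, or the still-silylated half may add in an aldol sense to the ketone of the acylated half. The fallback sets out from 5 and comes back at 8, making the two bonds of each ring in separate operations. 5 would be C-acylated at both CMe2 termini with methyl 3-chloro-3-oxopropanoate (ZnCl2, CH2Cl2, 0 °C; Mukaiyama-type acylation of a silyl enol ether) to give dimethyl 4,4,10,10-tetramethyl-3,5,9,11-tetraoxotridecanedioate F1. A twofold Dieckmann (intramolecular Claisen) cyclisation of F1 with KOtBu in THF, then acidification, should give 8. The non-nucleophilic base is chosen to avoid retro-Claisen cleavage of the 2,2-dimethyl-1,3-diketone.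

Step 3. 1,2-Hydrosilylation of the carbonyl groups, reductive aldol cyclisation of a rhodium enolate onto the second enone, or polymerisation of the α-methylene ketone may compete with the twofold 1,4-addition. The fallback sets out from 2 and comes back at 5 without passing through the enone. 2 with isopropylmagnesium chloride (THF, 0 °C, HCl quench) should give 2,8-dimethylnonane-3,7-dione F2. Acid-catalysed bromination (Br2, AcOH), which runs through the more substituted enol, should give 2,8-dibromo-2,8-dimethylnonane-3,7-dione F3. Reductive silylation of F3 with zinc dust and Et3SiCl (TMEDA, Et2O) should then give 5 with the enol ether fixed at the CMe2 carbons.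

Step 5. The O-to-C acyl migration may stop at the enol ester stage, further enol oxygens may be acylated, or the basic medium may open the methylene bridge by retro-Michael cleavage. The fallback sets out from 8 and comes back at 11: direct Friedel–Crafts-type C-acylation with 9 and AlCl3 in nitrobenzene at rt, the classical acidic acylation of filicinic acid, which needs no enol ester and no base; it makes no new compound (F0).

Further compounds
F1 | step 4 | dimethyl 4,4,10,10-tetramethyl-3,5,9,11-tetraoxotridecanedioate | COC(=O)CC(=O)C(C)(C)C(=O)CCCC(=O)C(C)(C)C(=O)CC(=O)OC
F2 | step 3 | 2,8-dimethylnonane-3,7-dione | CC(C)C(=O)CCCC(=O)C(C)C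
F3 | step 3 | 2,8-dibromo-2,8-dimethylnonane-3,7-dione | CC(C)(Br)C(=O)CCCC(=O)C(C)(C)Br
F0 | step 5 | none | none
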